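The route disconnects all four C2'–CH3 bonds of the two cyclopentane rings at once, leading back to a twofold-symmetric bis(2-aryl-2-methylcyclopentanone). The key step exploits the fact that in each five-membered ring the gem-dimethyl carbon C2' sits directly next to the aryl-bearing quaternary stereocentre C1'. A ketone at C2' has no α-hydrogen on that side, so Ti(CH3)2Cl2 can exchange each carbonyl oxygen for two methyl groups in one operation without touching C1'. The precursor is the (R,R)-diketone tetramethyl ether, built two-directionally from a bibenzyl dibromide by acetylation, cyclobutylidene Wittig reaction, asymmetric epoxidation and ring expansion. BBr3 then frees the two catechols.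

Key step: step 7

Assumption (a remark on the chemistry): the facial sense of the dioxirane epoxidation in step 5 is assigned from the spiro transition-state model for aryl alkenes (aryl group beside the oxazolidinone of the catalyst), which places the required (S)-epoxide with the L-glucose-derived antipode of the ketone. A trial on the mono-aryl alkene should confirm this, and if the sense is the reverse the D-glucose-derived ketone is used with nothing else changed.

Step 1
Reactants: 1 3-bromo-4,5-dimethoxybenzaldehyde (two molecules, joined carbonyl carbon to carbonyl carbon)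
Product: 3 (E)-1,2-bis(3-bromo-4,5-dimethoxyphenyl)ethene, via titanium pinacolate 2 (not isolated)
Conditions: 1 (2 equiv per molecule of 3), TiCl4, Zn, THF, 0 °C then reflux; aq. K2CO3
Reagents that add atoms: 3-bromo-4,5-dimethoxybenzaldehyde (a second molecule of 1), COc1cc(C=O)cc(Br)c1OC
Why: McMurry reductive homocoupling, in which low-valent titanium joins the carbonyl carbons of two molecules of 1 to the pinacolate 2 and deoxygenates it to the stilbene while aryl bromides are tolerated; the alkene geometry is immaterial because the double bond is saturated in the next step.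

Step 2
Reactants: 3 (E)-1,2-bis(3-bromo-4,5-dimethoxyphenyl)ethene
Product: 4 1,2-bis(3-bromo-4,5-dimethoxyphenyl)ethane
Conditions: TsNHNH2, NaOAc, DME/H2O, reflux
Reagents that add atoms: none
Why: Diimide reduction, in which HN=NH generated in the flask delivers two hydrogens to the stilbene double bond in a concerted cis transfer and leaves both C–Br bonds intact, which hydrogenation over palladium would endanger.

Step 3
Reactants: 4 1,2-bis(3-bromo-4,5-dimethoxyphenyl)ethane; 5 N-methoxy-N-methylacetamide
Product: 8 1,2-bis(3-acetyl-4,5-dimethoxyphenyl)ethane, via dilithio arene 6 (not isolated), via lithium hemiaminal adduct 7 (not isolated)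
Conditions: n-BuLi (2.2 equiv), THF, −78 °C; 5 (3 equiv), −78 to 0 °C; aq. HCl
Reagents that add atoms: N-methoxy-N-methylacetamide, CON(C)C(C)=O
Why: Bromine–lithium exchange followed by Weinreb ketone synthesis, in which exchange next to a methoxy group is fast at −78 °C and the chelated tetrahedral adduct 7 resists a second addition, so each aryllithium should give exactly one acetyl group on work-up.

Step 4
Reactants: 8 1,2-bis(3-acetyl-4,5-dimethoxyphenyl)ethane; 9 cyclobutyltriphenylphosphonium bromide
Product: 11 1,2-bis[3-(1-cyclobutylideneethyl)-4,5-dimethoxyphenyl]ethane, via cyclobutylidene ylide 10 (not isolated)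
Conditions: 9 (4 equiv), KOtBu, THF, 0 °C to reflux
Reagents that add atoms: cyclobutyltriphenylphosphonium bromide, [Br-].C1CCC1[P+](c1ccccc1)(c1ccccc1)c1ccccc1
Why: Wittig olefination with a reactive, non-stabilised small-ring ylide, the standard way from aryl methyl ketones to tetrasubstituted (1-arylethylidene)cyclobutanes; excess ylide offsets enolisation of the acetyl groups and any mono-alkene can be resubmitted.

Step 5
Reactants: 11 1,2-bis[3-(1-cyclobutylideneethyl)-4,5-dimethoxyphenyl]ethane
Product: 12 1,2-bis{3,4-dimethoxy-5-[(2S)-2-methyl-1-oxaspiro[2.3]hexan-2-yl]phenyl}ethane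
Conditions: glucose-derived spiro-oxazolidinone ketone catalyst, N-(4-methylphenyl), 4,5-O-isopropylidene (C17H19NO6, L-glucose-derived antipode, 0.3 equiv per alkene), Oxone (2KHSO5·KHSO4·K2SO4), K2CO3, Bu4NHSO4, DME–CH2(OMe)2/aq. K2CO3–AcOH buffer (pH 8), −10 °C; crude 12 carried on
Reagents that add atoms: potassium peroxymonosulfate (KHSO5), [K+].[O-]S(=O)(=O)OO
Why: Shi asymmetric epoxidation, in which the chiral dioxirane formed from the ketone and KHSO5 transfers oxygen to one face of each electron-rich tetrasubstituted alkene under catalyst control and so sets the aryl-bearing C2 stereocentre of each oxaspirohexane (the spiro carbon is not stereogenic), while two independent events on a twofold-symmetric substrate should enrich the C2-symmetric isomer at the cost of a minor meso isomer.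

Step 6
Reactants: 12 1,2-bis{3,4-dimethoxy-5-[(2S)-2-methyl-1-oxaspiro[2.3]hexan-2-yl]phenyl}ethane
Product: 13 1,2-bis{3,4-dimethoxy-5-[(1R)-1-methyl-2-oxocyclopentyl]phenyl}ethane
Conditions: Et2AlCl (3 equiv), toluene, −78 °C; aq. HCl; recrystallisation
Reagents that add atoms: none
Why: Lewis-acid-promoted ring expansion of an oxaspirohexane (a semipinacol-type 1,2-alkyl shift), in which a cyclobutane CH2 migrates to the benzylic carbon anti to the aluminium-bound oxygen under relief of four-ring strain, so each benzylic centre is inverted and the (S)-epoxide should give the (R)-2-aryl-2-methylcyclopentanone; recrystallisation of 13 should remove the meso diastereomer.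

Step 7
Reactants: 13 1,2-bis{3,4-dimethoxy-5-[(1R)-1-methyl-2-oxocyclopentyl]phenyl}ethane; 14 dimethylzinc
Product: 17 1,2-bis{3,4-dimethoxy-5-[(1S)-1,2,2-trimethylcyclopentyl]phenyl}ethane, via dimethyltitanium dichloride 15 (not isolated), via titanium alkoxide 16 (not isolated)
Conditions: TiCl4 (6 equiv), 14 (6 equiv), CH2Cl2, −30 °C; then 13, −30 to 0 °C; H2O quench
Reagents that add atoms: dimethylzinc, C[Zn]C (its methyl groups are passed on by dimethyltitanium dichloride 15, C[Ti](C)(Cl)Cl)
Why: This is the known titanium-mediated geminal dimethylation of ketones, precedented on 2-aryl-2-methylcyclopentanones: Ti(CH3)2Cl2 15 adds one methyl group to each titanium-bound carbonyl to give the tertiary alkoxide 16. The oxophilic titanium then lets each C2'–O bond ionise to a tertiary cation or tight ion pair that takes a second methyl group from titanium, so four C2'–CH3 bonds and both gem-dimethyl carbons form in one flask. No ring is closed and no stereocentre is created; C1' is untouched, and its descriptor changes from R in 13 to S in 17 only because the CIP rank of C2' falls below that of the aryl group. The selectivity required is methyl capture at the C2' cation ahead of proton loss to an alkene and ahead of a 1,2-shift of the electron-rich aryl group through a phenonium ion, which would degrade the configuration at C1'. The substrate secures the first addition because C1' bears no hydrogen and each ketone can enolise on one side only, and an excess of reagent at low temperature should keep methyl delivery faster than rearrangement. The stereochemical purity of 17 should be checked by chiral HPLC before deprotection.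

Step 8
Reactants: 17 1,2-bis{3,4-dimethoxy-5-[(1S)-1,2,2-trimethylcyclopentyl]phenyl}ethane
Product: 19 5,5'-(ethane-1,2-diyl)bis{3-[(1S)-1,2,2-trimethylcyclopentyl]benzene-1,2-diol}, via bis(bromodioxaborole) 18 (not isolated)
Conditions: BBr3 (8 equiv), CH2Cl2, −78 °C to rt; H2O, 0 °C, under argon
Reagents that add atoms: none
Why: Lewis-acid cleavage of aryl methyl ethers with BBr3, in which boron binds each methoxy oxygen and bromide removes the methyl group by SN2 displacement to give the cyclic bromoboronates 18 that hydrolyse to the catechols, while the all-carbon quaternary centres are inert.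

Compound list
1 | 3-bromo-4,5-dimethoxybenzaldehyde | COc1cc(C=O)cc(Br)c1OC | starting material
2 | titanium pinacolate, idealised as the cyclic dichlorotitanium 1,2-diolate of 1,2-bis(3-bromo-4,5-dimethoxyphenyl)ethane-1,2-diol | COc1cc(C2O[Ti](Cl)(Cl)OC2c2cc(OC)c(OC)c(Br)c2)cc(Br)c1OC | intermediate
3 | (E)-1,2-bis(3-bromo-4,5-dimethoxyphenyl)ethene | COc1cc(/C=C/c2cc(OC)c(OC)c(Br)c2)cc(Br)c1OC | intermediate
4 | 1,2-bis(3-bromo-4,5-dimethoxyphenyl)ethane | COc1cc(CCc2cc(OC)c(OC)c(Br)c2)cc(Br)c1OC | intermediate
5 | N-methoxy-N-methylacetamide | CON(C)C(C)=O | starting material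
6 | 1,2-bis(3-lithio-4,5-dimethoxyphenyl)ethane | COc1cc(CCc2cc(OC)c(OC)c([Li])c2)cc([Li])c1OC | intermediate
7 | dilithium bis(hemiaminal alkoxide) from twofold addition of 6 to 5 | COc1cc(CCc2cc(OC)c(OC)c(C(C)(O[Li])N(C)OC)c2)cc(C(C)(O[Li])N(C)OC)c1OC | intermediate
8 | 1,2-bis(3-acetyl-4,5-dimethoxyphenyl)ethane | COc1cc(CCc2cc(OC)c(OC)c(C(C)=O)c2)cc(C(C)=O)c1OC | intermediate
9 | cyclobutyltriphenylphosphonium bromide | [Br-].C1CCC1[P+](c1ccccc1)(c1ccccc1)c1ccccc1 | starting material
10 | cyclobutylidene(triphenyl)phosphorane | C1CC(C1)=P(c1ccccc1)(c1ccccc1)c1ccccc1 | intermediate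
11 | 1,2-bis[3-(1-cyclobutylideneethyl)-4,5-dimethoxyphenyl]ethane | COc1cc(CCc2cc(OC)c(OC)c(C(C)=C3CCC3)c2)cc(C(C)=C2CCC2)c1OC | intermediate
12 | 1,2-bis{3,4-dimethoxy-5-[(2S)-2-methyl-1-oxaspiro[2.3]hexan-2-yl]phenyl}ethane | COc1cc(CCc2cc(OC)c(OC)c([C@]3(C)OC34CCC4)c2)cc([C@]2(C)OC23CCC3)c1OC | intermediate
13 | 1,2-bis{3,4-dimethoxy-5-[(1R)-1-methyl-2-oxocyclopentyl]phenyl}ethane | COc1cc(CCc2cc(OC)c(OC)c([C@@]3(C)CCCC3=O)c2)cc([C@@]2(C)CCCC2=O)c1OC | intermediate
14 | dimethylzinc | C[Zn]C | starting material
15 | dimethyltitanium dichloride | C[Ti](C)(Cl)Cl | intermediate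
16 | bis[dichloro(methyl)titanium] alkoxide of 1,2-bis{5-[(1R)-2-hydroxy-1,2-dimethylcyclopentyl]-3,4-dimethoxyphenyl}ethane (C2' epimers) | COc1cc(CCc2cc(OC)c(OC)c([C@@]3(C)CCCC3(C)O[Ti](C)(Cl)Cl)c2)cc([C@@]2(C)CCCC2(C)O[Ti](C)(Cl)Cl)c1OC | intermediate
17 | 1,2-bis{3,4-dimethoxy-5-[(1S)-1,2,2-trimethylcyclopentyl]phenyl}ethane | COc1cc(CCc2cc(OC)c(OC)c([C@@]3(C)CCCC3(C)C)c2)cc([C@@]2(C)CCCC2(C)C)c1OC | intermediate
18 | 1,2-bis{2-bromo-7-[(1S)-1,2,2-trimethylcyclopentyl]-1,3,2-benzodioxaborol-5-yl}ethane | CC1(C)CCC[C@]1(C)c1cc(CCc2cc3OB(Br)Oc3c([C@@]3(C)CCCC3(C)C)c2)cc2OB(Br)Oc12 | intermediate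
19 | 5,5'-(ethane-1,2-diyl)bis{3-[(1S)-1,2,2-trimethylcyclopentyl]benzene-1,2-diol} | CC1(C)CCC[C@]1(C)c1cc(CCc2cc(O)c(O)c([C@@]3(C)CCCC3(C)C)c2)cc(O)c1O | target

Total step count: 8. Longest linear sequence: 8 steps (1 to 19).

Steps most likely to fail

Step 5. Oxygen transfer to the two hindered tetrasubstituted alkenes, each twisted by an ortho methoxy group, may be slow and poorly face-selective. Conversion may then stall at the mono-epoxide and the meso isomer may build up, and the acid-labile benzylic epoxide may open before the controlled rearrangement. The fallback sets out from 4 and comes back to the route at 13; it makes the quaternary centres by palladium-catalysed asymmetric α-arylation of a ketone enolate instead of by epoxidation and ring expansion. 2-Methylcyclopentanone is formylated (HCO2Et, NaH) and condensed with N-methylaniline to give the blocked ketone (E)-2-methyl-5-[(N-methylanilino)methylidene]cyclopentan-1-one F1. Dibromide 4 is coupled at both ends with the enolate of F1 (Pd2(dba)3, BINAP in the antipode that gives the R centres, NaOtBu, toluene), which should give 1,2-bis{3,4-dimethoxy-5-[(1R,3E)-1-methyl-3-[(N-methylanilino)methylidene]-2-oxocyclopentyl]phenyl}ethane F2; ortho-alkoxy aryl bromides lie at the hindered end of the scope of this reaction. Aqueous HCl in THF should hydrolyse the vinylogous amides to 1,2-bis{5-[(1R)-3-(hydroxymethylidene)-1-methyl-2-oxocyclopentyl]-3,4-dimethoxyphenyl}ethane F3, and aqueous NaOH then removes the formyl groups by retro-Claisen cleavage to give 13.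

Step 7. After the first methyl transfer the C2' cation may lose a proton to an endocyclic or exocyclic alkene, or be intercepted by migration of the electron-rich aryl group, which would lower the configurational purity at C1'. One of the two ends may also stop at the tertiary alcohol. The fallback sets out from 13 and comes back at 17; it introduces the two methyl groups stepwise without generating a cation at C2'. Wittig methylenation (Ph3P=CH2 from Ph3PCH3Br and KOtBu, toluene, reflux) should give 1,2-bis{3,4-dimethoxy-5-[(1S)-1-methyl-2-methylidenecyclopentyl]phenyl}ethane F4. Furukawa-type Simmons–Smith cyclopropanation (Et2Zn, CH2I2, CH2Cl2) should give 1,2-bis{3,4-dimethoxy-5-[(4S)-4-methylspiro[2.4]heptan-4-yl]phenyl}ethane F5. Hydrogenolysis of the unhindered CH2–CH2 bond of each cyclopropane (H2, PtO2, AcOH) then gives 17.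

Step 6. If the benzylic C–O bond of the aluminium-bound epoxide ionises fully before the ring CH2 migrates, the electron-rich aryl group can sustain an open cation and the inversion becomes leaky, which lowers the configurational purity at C1'. The fallback sets out from 11 and comes back at 13; it replaces the Lewis-acid shift by an iodide-mediated double displacement. Epoxidation of 11 with the antipodal ketone catalyst (the D-glucose-derived one under the assumption above) should give 1,2-bis{3,4-dimethoxy-5-[(2R)-2-methyl-1-oxaspiro[2.3]hexan-2-yl]phenyl}ethane F6. LiI in CH2Cl2 at room temperature should open each epoxide at the benzylic carbon with inversion to the dilithium alkoxide of 1,2-bis{3-[(1S)-1-(1-hydroxycyclobutyl)-1-iodoethyl]-4,5-dimethoxyphenyl}ethane F7. Each cyclobutanolate then expands with a second inversion by semipinacol displacement of iodide, so that net retention leads to 13 of the same configuration.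

Further compounds
F1 | step 5 | (E)-2-methyl-5-[(N-methylanilino)methylidene]cyclopentan-1-one (racemic) | CC1CC/C(=C\N(C)c2ccccc2)C1=O
F2 | step 5 | 1,2-bis{3,4-dimethoxy-5-[(1R,3E)-1-methyl-3-[(N-methylanilino)methylidene]-2-oxocyclopentyl]phenyl}ethane | COc1cc(CCc2cc(OC)c(OC)c([C@@]3(C)CC/C(=C\N(C)c4ccccc4)C3=O)c2)cc([C@@]2(C)CC/C(=C\N(C)c3ccccc3)C2=O)c1OC
F3 | step 5 | 1,2-bis{5-[(1R)-3-(hydroxymethylidene)-1-methyl-2-oxocyclopentyl]-3,4-dimethoxyphenyl}ethane | COc1cc(CCc2cc(OC)c(OC)c([C@@]3(C)CCC(=CO)C3=O)c2)cc([C@@]2(C)CCC(=CO)C2=O)c1OC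
F4 | step 7 | 1,2-bis{3,4-dimethoxy-5-[(1S)-1-methyl-2-methylidenecyclopentyl]phenyl}ethane | COc1cc(CCc2cc(OC)c(OC)c([C@@]3(C)CCCC3=C)c2)cc([C@@]2(C)CCCC2=C)c1OC
F5 | step 7 | 1,2-bis{3,4-dimethoxy-5-[(4S)-4-methylspiro[2.4]heptan-4-yl]phenyl}ethane | COc1cc(CCc2cc(OC)c(OC)c([C@@]3(C)CCCC34CC4)c2)cc([C@@]2(C)CCCC23CC3)c1OC
F6 | step 6 | 1,2-bis{3,4-dimethoxy-5-[(2R)-2-methyl-1-oxaspiro[2.3]hexan-2-yl]phenyl}ethane | COc1cc(CCc2cc(OC)c(OC)c([C@@]3(C)OC34CCC4)c2)cc([C@@]2(C)OC23CCC3)c1OC
F7 | step 6 | dilithium alkoxide of 1,2-bis{3-[(1S)-1-(1-hydroxycyclobutyl)-1-iodoethyl]-4,5-dimethoxyphenyl}ethane | COc1cc(CCc2cc(OC)c(OC)c([C@](C)(I)C3(O[Li])CCC3)c2)cc([C@](C)(I)C2(O[Li])CCC2)c1OC
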